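(The constants used here stand for no real mixture; the rest is arithmetic.)

5 questions stood before me, 4 of them yields of target and one a choice between the set-ups, and I looked for one number that could serve them together.

| flask | substrate | enzyme | remark | time |
|---|---|---|---|---|
| dusk | 45 mM | 4.5 µM | a single well-mixed tank run continuously and read at steady state, 40 min in it on average |  |
| midnight | 45 mM (fed, over 32.0 min) | 4.5 µM | all but substrate at the start; substrate goes in evenly over 32.0 min, the run ends at 40 min | 40 min |
| winter | 45 mM | 4.5 µM | a single well-mixed tank run continuously and read at steady state, 120 min in it on average |  |
| dawn | 45 mM | 4.5 µM | a closed flask charged with all of it at once and left for 40 min | 40 min |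

- the set-up with the highest amount of target at the outlet or at the end, in percent of the substrate put in ("none" if the first two lie within 2 percentage points) (dusk / midnight / winter / dawn / none)
- amount of target at the outlet or at the end, in percent of the substrate put in, dusk
- amount of target at the outlet or at the end, in percent of the substrate put in, midnight
- amount of target at the outlet or at the end, in percent of the substrate put in, winter
- amount of target at the outlet or at the end, in percent of the substrate put in, dawn

- a doubled species enters its step squared and goes two at a time
- the stated concentrations are those of everything mixed, before any reaction; amounts are the same in each set-up
- the feed brings no volume worth counting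
- run time (midnight): 40 min

In each set-up enzyme turns substrate into target and then, itself unchanged, turns target into over-reaction product, while pairs of enzyme stand aside as the resting dimer. Counting each dimer as two enzymes, its constant of 86000 /M left a free share of 0.661 of the 4.5 µM charged. Neither reaction step consumes enzyme, so I treated the loss of target as pseudo-first-order, with 125 /M/s times free enzyme giving 0.0223 /min. At the charged level, substrate disappeared at 0.471 /min, much faster than target, so I took the timing of target's birth from how substrate was supplied.

I then divided the rate at which target is destroyed in a tank by the rate at which the tank washes it out. The amount of target dropped out and left the loss number, the loss constant times the mean stay: 0.893 for dusk and 2.68 for winter. For a tank, the share of converted substrate surviving as target was therefore 52.8 % in dusk and 27.2 % in winter. For dawn, I counted target as born at the first moment and exposed for 40 min, which gave 40.9 % of the charge. For midnight, I counted target as born evenly over 32.0 min and then exposed for 8.00 min more, which gave 59.8 %. I therefore committed to midnight, ahead of dusk, dawn and winter.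

The forecast, holding that “target loss therefore depends mainly on how long target sits in the vessel”, chose midnight, with 47.9 % for dusk, 62.7 % for midnight, 25.9 % for winter and 43.4 % for dawn. The simulation gave midnight as best, with 47.9 % for dusk, 62.6 % for midnight, 25.9 % for winter and 43.4 % for dawn.

    substrate + enzyme → target + enzyme, rate k1*[substrate]^1.5*[enzyme]/(1 + ([substrate]/Kh1)^1.5) (Kh1 = 0.0552 M, k1 = 21600 /M^1.5/s)
    2 enzyme ⇌ resting dimer, settled at all times (K2 = 86000 /M)
    enzyme + target → enzyme + over-reaction product (k3 = 125 /M/s)

At dusk's outlet, the ratio of over-reaction product to target was 0.893, which is the loss number 0.893 read from the tank. At winter's outlet, the same ratio was 2.68, beside that tank's loss number of 2.68. Winter's 25.9 % of target is the case where the over-reaction step is the main reason for the shortfall, because striking out the step from enzyme + target to enzyme + over-reaction product raised winter's target to 95.4 %. That step accounted for 94 % of what was missing.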